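**Plan**

- Cuts, in retrosynthetic order: C12–C13 (alkylzinc/enol triflate coupling) into a silylated decalin iodide and an L-tartrate-derived fragment that already holds the butenolide; C18–O back to a C4 gem-dimethyl group; C8(OH)CH3 back to the C8 ketone; C6–C7 of ring B (aldol) to a ring A keto aldehyde; C9–C10 (Ireland–Claisen) back to ketoisophorone.
- Feature that allows the ring closure: ring B carries oxygen on C6 and on C8, 1,3 across C7, so C6–C7 is the bond of an aldol between a C6 aldehyde on C5 and a C8 methyl ketone on C9. C5 and C9 are then both α to a carbonyl and can equilibrate, so the quaternary C10 between them is the only ring-fusion centre that has to be secure before the ring is closed.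
- Forward: ring A from ketoisophorone, C10 by chirality transfer from a C2 carbinol, ring B by the aldol, then C8, then C18 (C–H oxidation directed by the 6α-hydroxyl). The side-chain fragment is built separately (butenolide by ring-closing metathesis), joined at C12–C13, then deprotected.
- Stereochemistry: C2 (transient) by asymmetric transfer hydrogenation, relayed to C10; C5, C6 and C9 in the aldol; C8 by α-face radical trapping; C4 by the peri relationship of the 6α-oxygen and C18; C14 and C15 from L-tartaric acid; C16 by Felkin–Anh reduction.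

Key step: step 9

Remark (numbering): labdane-type locants are used throughout, also for monocyclic intermediates. C1–C10 are the decalin carbons, C11–C12 the chain, C13 the alkene carbon with its exocyclic CH2, C14 and C15 the carbinols, C16 the butenolide CH–O, C17 the methyl on C8, C18 the CH2OH and C19 the methyl on C4, C20 the methyl on C10. α is the face of H-5, β the face of C20.

Remark (assumption): compounds 1, 4 and 23 are taken as commercial. The (S,S)-ligand in step 1 is assumed to give the (S)-carbinol by analogy with aryl ketones; the (R,R)-ligand would be used otherwise.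

**Route**

Step 1
Reactants: 1 2,6,6-trimethylcyclohex-2-ene-1,4-dione (ketoisophorone)
Product: 2 (4S)-4-hydroxy-2,6,6-trimethylcyclohex-2-en-1-one
Conditions: RuCl[(S,S)-TsDPEN](p-cymene) (0.5 mol%), HCO2H/Et3N (5:2), CH2Cl2, rt
Reagents that add atoms: none
Why: Noyori asymmetric transfer hydrogenation should reduce only the unhindered carbonyl (the future C2), since the other is flanked by the gem-dimethyl carbon and the methylated alkene carbon, and the catalyst sets the (S)-carbinol that later fixes C10.

Step 2
Reactants: 2 (4S)-4-hydroxy-2,6,6-trimethylcyclohex-2-en-1-one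
Product: 3 (1S)-3,5,5-trimethyl-4-methylidenecyclohex-2-en-1-ol
Conditions: Zn, CH2Br2, TiCl4 (reagent preformed in THF), CH2Cl2, 0 °C to rt
Reagents that add atoms: dibromomethane, BrCBr
Why: Takai–Lombardo methylenation is non-basic, so the hindered enone carbonyl (C5) should become the exocyclic C5=C6 alkene without deprotonation at the γ-carbon, which leaves the C2 stereocentre untouched.

Step 3
Reactants: 3 (1S)-3,5,5-trimethyl-4-methylidenecyclohex-2-en-1-ol; 4 4-(benzyloxy)butanoic acid
Product: 5 (1S)-3,5,5-trimethyl-4-methylidenecyclohex-2-en-1-yl 4-(benzyloxy)butanoate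
Conditions: DCC, DMAP (cat.), CH2Cl2, 0 °C to rt
Reagents that add atoms: none
Why: Steglich esterification acylates the acid-sensitive dienylic alcohol under neutral conditions and brings in the four carbons that become C8, C9, C11 and C12; no stereocentre is touched.

Step 4
Reactants: 5 (1S)-3,5,5-trimethyl-4-methylidenecyclohex-2-en-1-yl 4-(benzyloxy)butanoate
Product: 8 (2R)-4-(benzyloxy)-2-[(1R)-1,5,5-trimethyl-6-methylidenecyclohex-2-en-1-yl]butanoic acid, via (E)-silyl ketene acetal 6 (not isolated), via trimethylsilyl ester 7 (not isolated)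
Conditions: LiN(iPr)2, THF, −78 °C; Me3SiCl, Et3N; −78 °C to 60 °C; then 1 M HCl
Reagents that add atoms: none
Why: Ireland–Claisen rearrangement is suprafacial across the C2–C1=C10 allyl unit, so the C2–O configuration is relayed to the new quaternary C10 (C9 enters on the α face); the (E)-ketene acetal through the boat-like transition state usual for cyclohexenyl esters is expected to give the drawn C9 configuration, which remains correctable in step 9.

Step 5
Reactants: 8 (2R)-4-(benzyloxy)-2-[(1R)-1,5,5-trimethyl-6-methylidenecyclohex-2-en-1-yl]butanoic acid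
Product: 10 δ-lactone 4-[2-(benzyloxy)ethyl]-4a,8,8-trimethyl-1,4,4a,7,8,8a-hexahydro-3H-isochromen-3-one (trans-fused; C8 carbonyl joined through oxygen to C6; C1=C2 alkene; H-5 α, H-9 α, C20 β), via hydroxy acid 9 (not isolated)
Conditions: 9-BBN (2.5 equiv), THF, 0 °C to rt; NaOH, H2O2; then HCl to pH 2, p-TsOH (cat.), PhMe, 60 °C
Reagents that add atoms: hydrogen peroxide, OO
Why: Hydroboration–oxidation with 9-BBN should select the exocyclic 1,1-disubstituted C5=C6 alkene over the ring alkene, with boron on C6 and hydrogen delivered to C5 from the α face opposite the two pseudoaxial methyl groups (C19, C20); the δ-hydroxy acid then lactonises under acid.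

Step 6
Reactants: 10 unsaturated δ-lactone
Product: 11 saturated δ-lactone 4-[2-(benzyloxy)ethyl]-4a,8,8-trimethyloctahydro-3H-isochromen-3-one (same configuration as 10)
Conditions: H2 (1 atm), PtO2, EtOAc, rt
Reagents that add atoms: none
Why: Heterogeneous hydrogenation over PtO2 saturates the cis-disubstituted C1=C2 alkene, which served only to relay chirality, and should leave the benzyl ether and the lactone intact.

Step 7
Reactants: 11 saturated δ-lactone
Product: 12 12-(benzyloxy)-6-hydroxy-6,7-seco-13,14,15,16,17-pentanorlabdan-8-one (δ-hydroxy methyl ketone on ring A; open form shown, in equilibrium with its cyclic hemiketal)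
Conditions: MeLi (1.1 equiv), THF, −78 °C; aq. NH4Cl
Reagents that add atoms: methyllithium, [Li]C
Why: Single addition of an organolithium to a δ-lactone stops at the lithium hemiketal at low temperature, so work-up should give the methyl ketone (C7–C8) and free the C6 primary alcohol.

Step 8
Reactants: 12 δ-hydroxy methyl ketone
Product: 13 12-(benzyloxy)-8-oxo-6,7-seco-13,14,15,16,17-pentanorlabdan-6-al (ring A keto aldehyde: CHO on C5, 1-acetyl-3-(benzyloxy)propyl group on C10)
Conditions: Dess–Martin periodinane, CH2Cl2, 0 °C to rt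
Reagents that add atoms: none
Why: Dess–Martin oxidation converts the primary alcohol (through the open-chain tautomer) into the C6 aldehyde under neutral conditions that do not start the aldol prematurely.

Step 9
Reactants: 13 ring A keto aldehyde
Product: 14 12-(benzyloxy)-6α-hydroxy-13,14,15,16,17-pentanorlabdan-8-one (trans-decalin; H-5 α, H-9 α, C20 β)
Conditions: K2CO3 (0.3 equiv), MeOH, 0 °C to rt
Reagents that add atoms: none
Why: Intramolecular aldol addition: the base forms the methyl-side enolate of the C8 ketone (C7), which adds to the C6 aldehyde; the closest known reaction type is the base-mediated cyclisation of 1,5-keto aldehydes to 3-hydroxycyclohexanones. Ring B closes in the 6-(enolexo)-exo-trig mode through a chair-like transition state. C6 is set with the hydroxyl equatorial (α), because an axial C6–O bond would be 1,3-diaxial to both the C19 and the C20 methyl group, and the reversible retro-aldol pathway reinforces this. C5 and C9 are each α to a carbonyl in 13 or in 14, so a minor epimer at either centre should equilibrate towards the trans-fused decalin with the C9 chain equatorial, the non-epimerisable quaternary C10 being the reference. The step needs regioselectivity among the enolates and chemoselectivity against dehydration: only the C7 enolate can form a six-membered ring (the C9 or C5 enolates would give cyclobutanes), and the equatorial C6–O bond is poorly aligned with the enolate π system for E1cB loss of water, which the mild base and low temperature further disfavour.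

Step 10
Reactants: 14 6α-hydroxy-8-ketone
Product: 15 12-(benzyloxy)-13,14,15,16-tetranorlabd-8(17)-en-6α-ol
Conditions: Zn, CH2Br2, TiCl4, THF/CH2Cl2, rt
Reagents that add atoms: dibromomethane, BrCBr
Why: Takai–Lombardo methylenation converts the hindered, enolisable C8 ketone into the C8=C17 alkene without base, so the β-hydroxy ketone should neither eliminate nor undergo retro-aldol cleavage.

Step 11
Reactants: 15 8(17)-alkene
Product: 16 12-(benzyloxy)-13,14,15,16-tetranorlabdane-6α,8α-diol (C17 methyl β, axial)
Conditions: Co(acac)2 (20 mol%), PhSiH3, O2 (1 atm), THF, rt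
Reagents that add atoms: dioxygen, O=O
Why: Mukaiyama hydration (cobalt-mediated hydrogen-atom transfer to C17, then trapping of the tertiary C8 radical by O2) should place oxygen on the α face, away from the axial C20 methyl, giving the 8α-hydroxyl; a direct methyl addition to the ketone would be expected to give the C8 epimer.

Step 12
Reactants: 16 6α,8α-diol
Product: 19 12-(benzyloxy)-13,14,15,16-tetranorlabdane-6α,8α,18-triol, via diethylhydrosilyl ether 17 (not isolated), via oxasilinane 18 (not isolated)
Conditions: Et2SiH2, [Ir(cod)OMe]2 (0.5 mol%), THF, rt; then [Rh(cod)Cl]2 (2 mol%), Xantphos, norbornene, THF, 100 °C; then H2O2, KHCO3, THF/MeOH, 50 °C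
Reagents that add atoms: hydrogen peroxide, OO
Why: Alcohol-directed rhodium-catalysed δ-C–H silylation followed by Tamao–Fleming oxidation: the hydrosilyl ether of the equatorial 6α-hydroxyl can reach only the equatorial C18 methyl on C4 (peri relationship, six-membered oxasilinane), so the gem-dimethyl group is differentiated and C4 becomes the stereocentre with CH2OH α and CH3 β.

Step 13
Reactants: 19 6α,8α,18-triol
Product: 20 12-(benzyloxy)-6α,8α,18-tris(triethylsilyloxy)-13,14,15,16-tetranorlabdane
Conditions: Et3SiOTf, 2,6-lutidine, CH2Cl2, −78 to 0 °C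
Reagents that add atoms: triethylsilyl trifluoromethanesulfonate, CC[Si](CC)(CC)OS(=O)(=O)C(F)(F)F
Why: Silylation with the reactive silyl triflate protects the primary, secondary and tertiary hydroxyls in one operation, as the organolithium chemistry of step 23 requires.

Step 14
Reactants: 20 tris(triethylsilyl) ether
Product: 21 6α,8α,18-tris(triethylsilyloxy)-13,14,15,16-tetranorlabdan-12-ol
Conditions: H2 (1 atm), Pd/C, EtOAc, rt
Reagents that add atoms: none
Why: Hydrogenolysis of the benzyl ether frees the C12 alcohol; the silyl ethers are stable in neutral ethyl acetate and no alkene is present.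

Step 15
Reactants: 21 C12 primary alcohol
Product: 22 12-iodo-6α,8α,18-tris(triethylsilyloxy)-13,14,15,16-tetranorlabdane
Conditions: I2, PPh3, imidazole, CH2Cl2, 0 °C to rt
Reagents that add atoms: iodine, II
Why: Appel-type iodination converts the unhindered primary alcohol into the iodide by SN2 displacement of the alkoxyphosphonium ion.

Step 16
Reactants: 23 dimethyl (4R,5R)-2,2-dimethyl-1,3-dioxolane-4,5-dicarboxylate (dimethyl 2,3-O-isopropylidene-L-tartrate)
Product: 24 (4R,5R)-N4,N5-dimethoxy-N4,N5,2,2-tetramethyl-1,3-dioxolane-4,5-dicarboxamide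
Conditions: MeNH(OMe)·HCl, iPrMgCl, THF, −20 to 0 °C
Reagents that add atoms: N,O-dimethylhydroxylamine hydrochloride, CNOC.Cl
Why: Weinreb amide formation from both esters with the magnesium amide should proceed without epimerisation of the two dioxolane stereocentres, which become C14 and C15.

Step 17
Reactants: 24 bis(Weinreb amide)
Product: 25 (4R,5R)-5-acetyl-N-methoxy-N,2,2-trimethyl-1,3-dioxolane-4-carboxamide
Conditions: MeMgBr (1.2 equiv), THF, −15 °C
Reagents that add atoms: methylmagnesium bromide, C[Mg]Br
Why: Weinreb ketone synthesis: the chelated tetrahedral intermediate prevents over-addition, and with about one equivalent of Grignard reagent the C2-symmetric bis-amide should be mono-functionalised to the C13 methyl ketone.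

Step 18
Reactants: 25 methyl ketone
Product: 26 1-[(4R,5R)-5-[methoxy(methyl)carbamoyl]-2,2-dimethyl-1,3-dioxolan-4-yl]ethenyl trifluoromethanesulfonate
Conditions: KN(SiMe3)2, PhNTf2, THF, −78 °C
Reagents that add atoms: N-phenylbis(trifluoromethanesulfonimide), O=S(=O)(N(c1ccccc1)S(=O)(=O)C(F)(F)F)C(F)(F)F
Why: Kinetic deprotonation of the methyl group by the bulky amide base and O-sulfonylation of the enolate give the 1,1-disubstituted enol triflate, that is C13 with its future exocyclic methylene.

Step 19
Reactants: 26 enol triflate Weinreb amide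
Product: 27 1-[(4R,5R)-2,2-dimethyl-5-(2-methylprop-2-enoyl)-1,3-dioxolan-4-yl]ethenyl trifluoromethanesulfonate
Conditions: CH2=C(CH3)MgBr, THF, −20 to 0 °C
Reagents that add atoms: isopropenylmagnesium bromide, CC(=C)[Mg]Br
Why: A second Weinreb ketone synthesis gives the isopropenyl ketone; the enol triflate is inert to the Grignard reagent in the absence of a transition metal.

Step 20
Reactants: 27 isopropenyl ketone
Product: 28 1-[(4R,5S)-5-[(1R)-1-hydroxy-2-methylprop-2-en-1-yl]-2,2-dimethyl-1,3-dioxolan-4-yl]ethenyl trifluoromethanesulfonate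
Conditions: NaBH4, CeCl3·7H2O, MeOH, −78 °C
Reagents that add atoms: none
Why: Luche 1,2-reduction of the enone under Felkin–Anh control (C15–O bond antiperiplanar to the incoming hydride) should set C16 syn to the C15 oxygen, as the target requires.

Step 21
Reactants: 28 allylic alcohol
Product: 29 (1R)-1-[(4S,5R)-2,2-dimethyl-5-[1-(trifluoromethanesulfonyloxy)ethenyl]-1,3-dioxolan-4-yl]-2-methylprop-2-en-1-yl prop-2-enoate
Conditions: CH2=CHCOCl, Et3N, DMAP (cat.), CH2Cl2, −20 °C
Reagents that add atoms: acryloyl chloride, C=CC(=O)Cl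
Why: O-acylation of the secondary allylic alcohol with the acid chloride gives the diene for ring closure without touching C16.

Step 22
Reactants: 29 acrylate
Product: 30 1-[(4R,5S)-2,2-dimethyl-5-[(2R)-3-methyl-5-oxo-2,5-dihydrofuran-2-yl]-1,3-dioxolan-4-yl]ethenyl trifluoromethanesulfonate
Conditions: second-generation Grubbs catalyst (5 mol%), PhMe, 80 °C
Reagents that add atoms: none
Why: Ring-closing metathesis between the acrylate and the isopropenyl group forms the 4-methylbutenolide with loss of ethene; the electron-poor enol triflate alkene should not take part.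

Step 23
Reactants: 22 C12 iodide; 30 enol triflate butenolide
Product: 33 fully protected target (6α,8α,18-tris(triethylsilyl) ether, 14,15-acetonide), via alkyllithium 31 (not isolated), via alkylzinc chloride 32 (not isolated)
Conditions: t-BuLi (2.1 equiv), Et2O, −78 °C; ZnCl2, THF, −78 °C to rt; then 30, Pd(PPh3)4 (5 mol%), THF, rt to 40 °C
Reagents that add atoms: none
Why: Negishi coupling: iodine–lithium exchange and transmetalation to zinc give a primary alkylzinc that couples with the enol triflate under zerovalent palladium catalysis to form the C12–C13 bond, and the alkylzinc is too mild to attack the butenolide.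

Step 24
Reactants: 33 fully protected target
Product: 34 CNP0301623.1 (target)
Conditions: AcOH/THF/H2O (3:1:1), 45 °C
Reagents that add atoms: none
Why: Acid-catalysed hydrolysis removes the three triethylsilyl ethers and the acetonide in one operation under conditions mild enough for the tertiary C8 alcohol, the allylic C14 alcohol and the butenolide.

**Compound list**

1 | 2,6,6-trimethylcyclohex-2-ene-1,4-dione (ketoisophorone) | CC1=CC(=O)CC(C)(C)C1=O | starting material
2 | (4S)-4-hydroxy-2,6,6-trimethylcyclohex-2-en-1-one | CC1=C[C@@H](O)CC(C)(C)C1=O | intermediate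
3 | (1S)-3,5,5-trimethyl-4-methylidenecyclohex-2-en-1-ol | CC1=C[C@@H](O)CC(C)(C)C1=C | intermediate
4 | 4-(benzyloxy)butanoic acid | OC(=O)CCCOCc1ccccc1 | starting material
5 | (1S)-3,5,5-trimethyl-4-methylidenecyclohex-2-en-1-yl 4-(benzyloxy)butanoate | CC1=C[C@@H](OC(=O)CCCOCc2ccccc2)CC(C)(C)C1=C | intermediate
6 | (E)-O-trimethylsilyl ketene acetal of ester 5 | CC1=C[C@@H](O/C(O[Si](C)(C)C)=C\CCOCc2ccccc2)CC(C)(C)C1=C | intermediate (not isolated)
7 | trimethylsilyl ester of acid 8 | C[Si](C)(C)OC(=O)[C@H](CCOCc1ccccc1)[C@@]2(C)C=CCC(C)(C)C2=C | intermediate (not isolated)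
8 | (2R)-4-(benzyloxy)-2-[(1R)-1,5,5-trimethyl-6-methylidenecyclohex-2-en-1-yl]butanoic acid | OC(=O)[C@H](CCOCc1ccccc1)[C@@]2(C)C=CCC(C)(C)C2=C | intermediate
9 | hydroxy acid: 8 with the exocyclic methylene turned into CH2OH on C5 (H-5 α, CH2OH cis to C20) | OC(=O)[C@H](CCOCc1ccccc1)[C@@]2(C)C=CCC(C)(C)[C@@H]2CO | intermediate (not isolated)
10 | 4-[2-(benzyloxy)ethyl]-4a,8,8-trimethyl-1,4,4a,7,8,8a-hexahydro-3H-isochromen-3-one, trans-fused (C8 lactone to O–C6, C1=C2 alkene) | c1ccccc1COCC[C@@H]1[C@@]2(C)C=CCC(C)(C)[C@@H]2COC1=O | intermediate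
11 | 4-[2-(benzyloxy)ethyl]-4a,8,8-trimethyloctahydro-3H-isochromen-3-one, trans-fused | c1ccccc1COCC[C@@H]1[C@@]2(C)CCCC(C)(C)[C@@H]2COC1=O | intermediate
12 | 12-(benzyloxy)-6-hydroxy-6,7-seco-13,14,15,16,17-pentanorlabdan-8-one | c1ccccc1COCC[C@@H](C(C)=O)[C@@]1(C)CCCC(C)(C)[C@@H]1CO | intermediate
13 | 12-(benzyloxy)-8-oxo-6,7-seco-13,14,15,16,17-pentanorlabdan-6-al | c1ccccc1COCC[C@@H](C(C)=O)[C@@]1(C)CCCC(C)(C)[C@@H]1C=O | intermediate
14 | 12-(benzyloxy)-6α-hydroxy-13,14,15,16,17-pentanorlabdan-8-one | c1ccccc1COCC[C@@H]1[C@@]2(C)CCCC(C)(C)[C@@H]2[C@@H](O)CC1=O | intermediate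
15 | 12-(benzyloxy)-13,14,15,16-tetranorlabd-8(17)-en-6α-ol | c1ccccc1COCC[C@@H]1[C@@]2(C)CCCC(C)(C)[C@@H]2[C@@H](O)CC1=C | intermediate
16 | 12-(benzyloxy)-13,14,15,16-tetranorlabdane-6α,8α-diol | c1ccccc1COCC[C@@H]1[C@@]2(C)CCCC(C)(C)[C@@H]2[C@@H](O)C[C@@]1(C)O | intermediate
17 | 6-O-(diethylsilyl) ether of 16 | c1ccccc1COCC[C@@H]1[C@@]2(C)CCCC(C)(C)[C@@H]2[C@@H](O[SiH](CC)CC)C[C@@]1(C)O | intermediate (not isolated)
18 | 6α-O,18-C-bridged diethyl oxasilinane of 16 | c1ccccc1COCC[C@@H]1[C@@]2(C)CCC[C@@]3(C)C[Si](CC)(CC)O[C@H]([C@H]23)C[C@@]1(C)O | intermediate (not isolated)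
19 | 12-(benzyloxy)-13,14,15,16-tetranorlabdane-6α,8α,18-triol | c1ccccc1COCC[C@@H]1[C@@]2(C)CCC[C@@](C)(CO)[C@@H]2[C@@H](O)C[C@@]1(C)O | intermediate
20 | 12-(benzyloxy)-6α,8α,18-tris(triethylsilyloxy)-13,14,15,16-tetranorlabdane | c1ccccc1COCC[C@@H]1[C@@]2(C)CCC[C@@](C)(CO[Si](CC)(CC)CC)[C@@H]2[C@@H](O[Si](CC)(CC)CC)C[C@@]1(C)O[Si](CC)(CC)CC | intermediate
21 | 6α,8α,18-tris(triethylsilyloxy)-13,14,15,16-tetranorlabdan-12-ol | OCC[C@@H]1[C@@]2(C)CCC[C@@](C)(CO[Si](CC)(CC)CC)[C@@H]2[C@@H](O[Si](CC)(CC)CC)C[C@@]1(C)O[Si](CC)(CC)CC | intermediate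
22 | 12-iodo-6α,8α,18-tris(triethylsilyloxy)-13,14,15,16-tetranorlabdane | ICC[C@@H]1[C@@]2(C)CCC[C@@](C)(CO[Si](CC)(CC)CC)[C@@H]2[C@@H](O[Si](CC)(CC)CC)C[C@@]1(C)O[Si](CC)(CC)CC | intermediate
23 | dimethyl (4R,5R)-2,2-dimethyl-1,3-dioxolane-4,5-dicarboxylate | COC(=O)[C@@H]1OC(C)(C)O[C@H]1C(=O)OC | starting material
24 | (4R,5R)-N4,N5-dimethoxy-N4,N5,2,2-tetramethyl-1,3-dioxolane-4,5-dicarboxamide | CON(C)C(=O)[C@@H]1OC(C)(C)O[C@H]1C(=O)N(C)OC | intermediate
25 | (4R,5R)-5-acetyl-N-methoxy-N,2,2-trimethyl-1,3-dioxolane-4-carboxamide | CC(=O)[C@@H]1OC(C)(C)O[C@H]1C(=O)N(C)OC | intermediate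
26 | 1-[(4R,5R)-5-[methoxy(methyl)carbamoyl]-2,2-dimethyl-1,3-dioxolan-4-yl]ethenyl trifluoromethanesulfonate | C=C(OS(=O)(=O)C(F)(F)F)[C@@H]1OC(C)(C)O[C@H]1C(=O)N(C)OC | intermediate
27 | 1-[(4R,5R)-2,2-dimethyl-5-(2-methylprop-2-enoyl)-1,3-dioxolan-4-yl]ethenyl trifluoromethanesulfonate | C=C(OS(=O)(=O)C(F)(F)F)[C@@H]1OC(C)(C)O[C@H]1C(=O)C(C)=C | intermediate
28 | 1-[(4R,5S)-5-[(1R)-1-hydroxy-2-methylprop-2-en-1-yl]-2,2-dimethyl-1,3-dioxolan-4-yl]ethenyl trifluoromethanesulfonate | C=C(OS(=O)(=O)C(F)(F)F)[C@@H]1OC(C)(C)O[C@H]1[C@H](O)C(C)=C | intermediate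
29 | acrylate ester of 28 at the C16 hydroxyl | C=C(OS(=O)(=O)C(F)(F)F)[C@@H]1OC(C)(C)O[C@H]1[C@H](OC(=O)C=C)C(C)=C | intermediate
30 | 1-[(4R,5S)-2,2-dimethyl-5-[(2R)-3-methyl-5-oxo-2,5-dihydrofuran-2-yl]-1,3-dioxolan-4-yl]ethenyl trifluoromethanesulfonate | C=C(OS(=O)(=O)C(F)(F)F)[C@@H]1OC(C)(C)O[C@H]1[C@@H]2OC(=O)C=C2C | intermediate
31 | 12-lithio derivative of 22 | [Li]CC[C@@H]1[C@@]2(C)CCC[C@@](C)(CO[Si](CC)(CC)CC)[C@@H]2[C@@H](O[Si](CC)(CC)CC)C[C@@]1(C)O[Si](CC)(CC)CC | intermediate (not isolated)
32 | 12-(chlorozincio) derivative of 22 | Cl[Zn]CC[C@@H]1[C@@]2(C)CCC[C@@](C)(CO[Si](CC)(CC)CC)[C@@H]2[C@@H](O[Si](CC)(CC)CC)C[C@@]1(C)O[Si](CC)(CC)CC | intermediate (not isolated)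
33 | target as its 6α,8α,18-tris(triethylsilyl) ether and 14,15-O-isopropylidene acetal | C=C(CC[C@@H]1[C@@]2(C)CCC[C@@](C)(CO[Si](CC)(CC)CC)[C@@H]2[C@@H](O[Si](CC)(CC)CC)C[C@@]1(C)O[Si](CC)(CC)CC)[C@@H]3OC(C)(C)O[C@H]3[C@@H]4OC(=O)C=C4C | intermediate
34 | CNP0301623.1 | C=C(CC[C@@H]1[C@@]2(C)CCC[C@@](C)(CO)[C@@H]2[C@@H](O)C[C@@]1(C)O)[C@H](O)[C@@H](O)[C@@H]1OC(=O)C=C1C | target

**Step count**

Total: 24 steps. Longest linear sequence: 17 steps (steps 1–15, 23 and 24); the side-chain fragment takes 7 steps (16–22).

**Steps most likely to fail**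

Step 9 (aldol ring closure). The risk is loss of water from the β-hydroxy ketone by E1cB elimination under the basic conditions, or slow equilibration at C9, before clean ring closure is complete.

Step 12 (directed C–H silylation and oxidation). The risk is poor site selectivity of the C–H silylation (attack at another methyl or methylene group) or low turnover caused by the free tertiary hydroxyl and the benzyl ether. The fallback sets out from 16 and uses an alkoxyl-radical 1,5-hydrogen transfer (Barton nitrite photolysis) in place of the metal insertion. NOCl/pyridine should nitrosate the secondary 6α-hydroxyl to the nitrite ester F1. Irradiation (Hg lamp, benzene) should move the NO group to C18, which after tautomerisation gives the 18-oxime F2. TiCl3/NH4OAc in aqueous dioxane should cleave the oxime reductively (N–O reduction to the imine, then hydrolysis) to the 18-aldehyde F3 (in equilibrium with its 6,18-lactol), and NaBH4 in MeOH should reduce it to the triol, where the fallback comes back to the route at 19.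

Step 2 (methylenation of the hindered enone). The risk is incomplete methylenation of the hindered, conjugated carbonyl or ionisation of the allylic hydroxyl by the Lewis-acidic reagent. The fallback sets out from 2 and replaces the titanium carbenoid by a Peterson olefination. t-BuMe2SiCl/imidazole should give the silyl ether F4, and Me3SiCH2Li with CeCl3 (THF, −78 °C) should add 1,2 to the enone to give the β-hydroxysilane F5. HF·pyridine in MeCN should then bring about both the elimination and the loss of the silyl ether, which returns to the route at 3.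

Further compounds
F1 | step 12 | 6α-nitrite ester of diol 16 | c1ccccc1COCC[C@@H]1[C@@]2(C)CCCC(C)(C)[C@@H]2[C@@H](ON=O)C[C@@]1(C)O
F2 | step 12 | 12-(benzyloxy)-6α,8α-dihydroxy-13,14,15,16-tetranorlabdan-18-al oxime | c1ccccc1COCC[C@@H]1[C@@]2(C)CCC[C@@](C)(C=NO)[C@@H]2[C@@H](O)C[C@@]1(C)O
F3 | step 12 | 12-(benzyloxy)-6α,8α-dihydroxy-13,14,15,16-tetranorlabdan-18-al | c1ccccc1COCC[C@@H]1[C@@]2(C)CCC[C@@](C)(C=O)[C@@H]2[C@@H](O)C[C@@]1(C)O
F4 | step 2 | (4S)-4-(tert-butyldimethylsilyloxy)-2,6,6-trimethylcyclohex-2-en-1-one | CC1=C[C@@H](O[Si](C)(C)C(C)(C)C)CC(C)(C)C1=O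
F5 | step 2 | (4S)-4-(tert-butyldimethylsilyloxy)-2,6,6-trimethyl-1-[(trimethylsilyl)methyl]cyclohex-2-en-1-ol | CC1=C[C@@H](O[Si](C)(C)C(C)(C)C)CC(C)(C)C1(O)C[Si](C)(C)C
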